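**Plan** (chromene numbering of the target: O1, C2, C3, C4, C4a, C5–C8, C8a)

1. Retrosynthesis: cut the enol ether bond O1–C8a and the ring A bond C8–C8a (back to a triketone lactone), then C5–C6 (acid chloride plus β-diketone), then the C3=C4 alkene of the pyran ring (back to a prochiral triene).
2. Enabling feature: the pyran ring (O1, C2 with its two methyls, the cis C3=C4 alkene, C4a) hangs from quaternary C4a, whose other two neighbours C8a and C5 are both at the carboxyl level. The ring therefore maps onto the lactone of an α-vinylmalonate that carries two identical 1,1-dimethylallyl ester arms.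
3. Forward: malonate diester, ethylidene malonate, deconjugative prenylation; ring-closing metathesis closes the dihydropyranone (O1, C2, C3, C4, C4a, C8a); the free ester arm becomes the acid chloride and C-acylates a β-diketone (C5–C6); Dieckmann closure gives ring A (C8–C8a); acid re-forms the pyran as the C8=C8a enol ether.
4. Stereochemistry: C4a is the only stereocentre. It is created in the metathesis step by catalyst-controlled choice between the two enantiotopic ester arms and, being quaternary and non-enolisable, is carried unchanged to the target.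

Key step: step 4

Assumption: the sense of induction in step 4 cannot be predicted for this substrate, so the diolate antipode that delivers the (3S)-lactone is to be fixed in an initial screen; the enolisable polycarbonyl compounds are drawn as single tautomers.

**Route**

Step 1
Reactants: 1 malonyl dichloride; 2 2-methylbut-3-en-2-ol (2.2 equiv)
Product: 3 bis(2-methylbut-3-en-2-yl) propanedioate
Conditions: PhNMe2 (2.2 equiv), CHCl3, 0 °C to 40 °C
Reagents that add atoms: none
Why: Esterification of a tertiary alcohol by the diacid chloride with an aniline base as HCl acceptor is the standard way to malonates of tertiary alcohols such as di-tert-butyl malonate, and the mild base limits ketene formation from 1 and ionisation of the allylic alcohol.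

Step 2
Reactants: 3; 4 acetaldehyde (3 equiv)
Product: 5 bis(2-methylbut-3-en-2-yl) 2-ethylidenepropanedioate
Conditions: TiCl4 (2 equiv), pyridine (4 equiv), THF, 0 °C to rt
Reagents that add atoms: none
Why: Knoevenagel condensation under TiCl4/pyridine conditions, in which the titanium enolate of 3 adds to the aldehyde and the titanium aldolate eliminates at low temperature, gives alkylidene malonates of enolisable aliphatic aldehydes without the Michael bis-adducts of amine catalysis, and the THF/pyridine-complexed Lewis acid at 0 °C should leave the tertiary allyl esters intact.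

Step 3
Reactants: 5; 6 1-bromo-3-methylbut-2-ene (prenyl bromide)
Product: 8 bis(2-methylbut-3-en-2-yl) 2-ethenyl-2-(3-methylbut-2-en-1-yl)propanedioate, via potassium dienolate 7 (not isolated)
Conditions: KN(SiMe3)2 (1.1 equiv), THF, −78 °C (5 added to the base); then 6, −78 to 0 °C
Reagents that add atoms: none
Why: Deconjugative α-alkylation of an alkylidene malonate: the only acidic hydrogens of 5 are on the γ-methyl group, the extended enolate 7 reacts with the primary allylic bromide at its α-carbon (SN2), and the non-nucleophilic silylamide avoids conjugate addition, so the quaternary carbon bearing vinyl and prenyl groups is formed in an achiral, prochiral triene.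

Step 4
Reactants: 8
Product: 9 2-methylbut-3-en-2-yl (3S)-6,6-dimethyl-3-(3-methylbut-2-en-1-yl)-2-oxo-3,6-dihydro-2H-pyran-3-carboxylate
Conditions: Mo(N-2,6-iPr2C6H3)(CHCMe2Ph)[3,3'-tBu2-5,5',6,6'-Me4-biphenyl-2,2'-diolate] (5–10 mol %, the diolate antipode that gives (3S)-lactone 9), C6H6 (0.02 M), 22 to 50 °C, argon sweep
Reagents that add atoms: none
Why: The Mo alkylidene takes up a terminal vinyl group, [2+2] cycloaddition with the second vinyl group gives a molybdacyclobutane, and cycloreversion expels ethene while forming the C4=C5 bond of the pyranone (C3=C4 of the target). The closest known reaction type is catalytic enantioselective ring-closing metathesis of achiral trienes with chiral Mo imido alkylidene diolates, which has been used to set fully substituted carbon stereocentres. The six-membered lactone closes by olefin metathesis between the vinyl group on the malonate carbon and the vinyl group of one ester arm, the ring size enforcing the cis alkene and the gem-dimethyl groups favouring the reactive ester rotamer. The stereocentre arises because only one of the two enantiotopic ester arms enters the ring, and the chiral diolate on Mo decides which one through diastereomeric metallacyclobutane transition states (catalyst control). The step needs arm selection and chemoselectivity for terminal alkenes: the malonate carbon carries a single vinyl group, so only one six-membered closure is possible, while the prenyl alkene is trisubstituted and could only close a seven-membered lactone. Ethene is swept out and the temperature kept at or below 50 °C so that neither reversal nor Cope rearrangement of the 1,5-diene in 8 intervenes.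

Step 5
Reactants: 9
Product: 10 (3S)-6,6-dimethyl-3-(3-methylbut-2-en-1-yl)-2-oxo-3,6-dihydro-2H-pyran-3-carboxylic acid
Conditions: Pd(PPh3)4 (5 mol %), morpholine (3 equiv), THF, 0 °C to rt; cold aq. KHSO4
Reagents that add atoms: none
Why: Tsuji–Trost deallylation: zerovalent palladium ionises the acyclic 1,1-dimethylallyl ester through its unhindered terminal alkene and morpholine traps the allyl fragment, whereas the allylic C–O bond of the lactone lies next to a cis ring alkene between two fully substituted carbons that should not coordinate to Pd, the quaternary stereocentre is untouched, and the malonic half-acid is kept at or below room temperature to avoid decarboxylation.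

Step 6
Reactants: 11 6-methylhept-5-en-2-one; 12 methyl 2-methylpropanoate (2 equiv)
Product: 13 2,9-dimethyldec-8-ene-3,5-dione
Conditions: NaH (2.2 equiv), THF, reflux (11 added slowly to NaH and 12); aq. HCl
Reagents that add atoms: none
Why: Crossed Claisen condensation of a methyl ketone with an ester: acylation at the methyl group gives the β-diketone, whose sodium enolate drains the equilibrium, while self-condensation of the isobutyrate is unproductive because its product has no acidic hydrogen between the carbonyls.

Step 7
Reactants: 10
Product: 14 (3R)-6,6-dimethyl-3-(3-methylbut-2-en-1-yl)-2-oxo-3,6-dihydro-2H-pyran-3-carbonyl chloride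
Conditions: Me2C=C(Cl)NMe2 (1.2 equiv), CH2Cl2, 0 °C to rt; used crude
Reagents that add atoms: 1-chloro-N,N,2-trimethylprop-1-en-1-amine, CC(C)=C(Cl)N(C)C
Why: Acid chloride formation with an α-chloroenamine proceeds under neutral conditions without HCl, which protects the prenyl double bond and the lactone, and the acid has no α-hydrogen so neither ketene formation nor epimerisation is possible (the descriptor becomes R only through the priority of the COCl group).

Step 8
Reactants: 13; 14
Product: 16 (3S)-6,6-dimethyl-3-(3-methylbut-2-en-1-yl)-3-[7-methyl-2-(2-methylpropanoyl)-3-oxooct-6-enoyl]-3,6-dihydro-2H-pyran-2-one, via chloromagnesium enolate 15 (not isolated)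
Conditions: MgCl2 (1.2 equiv), pyridine (2.5 equiv), CH2Cl2, 0 °C; then 14 in CH2Cl2, 0 °C to rt; cold 0.5 M HCl
Reagents that add atoms: none
Why: Magnesium-mediated C-acylation of a β-dicarbonyl compound (soft enolisation with MgCl2 and an amine): chelation in 15 ties up both oxygens and directs the acid chloride to the central carbon, the more acidic triacylmethane product stays chelated and is not acylated again, and the stereocentre is a spectator (side-chain C2 of 16 is enolised and carries no fixed configuration).

Step 9
Reactants: 16
Product: 18 (6R)-3,5-dihydroxy-6-[(1Z)-3-hydroxy-3-methylbut-1-en-1-yl]-4,6-bis(3-methylbut-2-en-1-yl)-2-(2-methylpropanoyl)cyclohexa-2,4-dien-1-one, via dilithium dianion 17 (not isolated)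
Conditions: LiN(iPr)2 (3.2 equiv), THF, −78 to 0 °C; sat. aq. NH4Cl; crude used directly
Reagents that add atoms: none
Why: Dieckmann (intramolecular Claisen) condensation via the dianion: the first equivalent of amide removes the triacylmethane hydrogen, the second removes kinetically a methylene hydrogen at C8 in preference to the isobutyryl methine, the C8 carbanion closes ring A by six-membered (6-exo-trig) attack on the lactone carbonyl C8a, the tetrahedral intermediate expels the tertiary alkoxide, and the product is held as its polyanion until the quench, with quaternary C4a unaffected.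

Step 10
Reactants: 18
Product: 19 (4aR)-7-hydroxy-2,2-dimethyl-4a,8-bis(3-methylbut-2-en-1-yl)-6-(2-methylpropanoyl)-2H-chromen-5(4aH)-one
Conditions: PPTS (10 mol %), 4 Å MS, CH2Cl2, rt
Reagents that add atoms: none
Why: Acid-catalysed vinylogous esterification (hemiketalisation and dehydration) of a cyclic 1,3-dione by the cis-tethered tertiary alcohol closes the six-membered pyran, closure at C8a is expected over C5 because C8a belongs to the free vinylogous acid C7–C8–C8a whereas C5 is tied up in the hydrogen-bonded 2-acyl-1,3-dione chelate that the C8a product keeps, and the mild acid should spare the prenyl groups.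

**Compound list**

1 | malonyl dichloride | O=C(Cl)CC(=O)Cl | starting material
2 | 2-methylbut-3-en-2-ol | CC(C)(O)C=C | starting material
3 | bis(2-methylbut-3-en-2-yl) propanedioate | C=CC(C)(C)OC(=O)CC(=O)OC(C)(C)C=C | intermediate
4 | acetaldehyde | CC=O | starting material
5 | bis(2-methylbut-3-en-2-yl) 2-ethylidenepropanedioate | CC=C(C(=O)OC(C)(C)C=C)C(=O)OC(C)(C)C=C | intermediate
6 | 1-bromo-3-methylbut-2-ene | CC(C)=CCBr | starting material
7 | potassium dienolate of 5 (potassium 2-ethenyl-1,3-bis[(2-methylbut-3-en-2-yl)oxy]-3-oxoprop-1-en-1-olate) | [K+].C=CC(C(=O)OC(C)(C)C=C)=C([O-])OC(C)(C)C=C | intermediate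
8 | bis(2-methylbut-3-en-2-yl) 2-ethenyl-2-(3-methylbut-2-en-1-yl)propanedioate | C=CC(C)(C)OC(=O)C(C=C)(CC=C(C)C)C(=O)OC(C)(C)C=C | intermediate
9 | 2-methylbut-3-en-2-yl (3S)-6,6-dimethyl-3-(3-methylbut-2-en-1-yl)-2-oxo-3,6-dihydro-2H-pyran-3-carboxylate | O=C1OC(C)(C)C=C[C@@]1(CC=C(C)C)C(=O)OC(C)(C)C=C | intermediate
10 | (3S)-6,6-dimethyl-3-(3-methylbut-2-en-1-yl)-2-oxo-3,6-dihydro-2H-pyran-3-carboxylic acid | O=C1OC(C)(C)C=C[C@@]1(CC=C(C)C)C(=O)O | intermediate
11 | 6-methylhept-5-en-2-one | CC(=O)CCC=C(C)C | starting material
12 | methyl 2-methylpropanoate | COC(=O)C(C)C | starting material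
13 | 2,9-dimethyldec-8-ene-3,5-dione | CC(C)C(=O)CC(=O)CCC=C(C)C | intermediate
14 | (3R)-6,6-dimethyl-3-(3-methylbut-2-en-1-yl)-2-oxo-3,6-dihydro-2H-pyran-3-carbonyl chloride | O=C1OC(C)(C)C=C[C@@]1(CC=C(C)C)C(Cl)=O | intermediate
15 | chloromagnesium enolate of 13 (chloromagnesium 2,9-dimethyl-3-oxodeca-4,8-dien-5-olate) | [Mg+2].[Cl-].CC(C)C(=O)C=C([O-])CCC=C(C)C | intermediate
16 | (3S)-6,6-dimethyl-3-(3-methylbut-2-en-1-yl)-3-[7-methyl-2-(2-methylpropanoyl)-3-oxooct-6-enoyl]-3,6-dihydro-2H-pyran-2-one (side-chain C2 enolised, no fixed configuration) | O=C1OC(C)(C)C=C[C@@]1(CC=C(C)C)C(=O)C(C(=O)C(C)C)C(=O)CCC=C(C)C | intermediate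
17 | dilithium dianion of 16 (enolate at the triacylmethane carbon and at C8) | [Li+].[Li+].O=C1OC(C)(C)C=C[C@@]1(CC=C(C)C)C(=O)C(C([O-])=CCC=C(C)C)=C([O-])C(C)C | intermediate
18 | (6R)-3,5-dihydroxy-6-[(1Z)-3-hydroxy-3-methylbut-1-en-1-yl]-4,6-bis(3-methylbut-2-en-1-yl)-2-(2-methylpropanoyl)cyclohexa-2,4-dien-1-one | CC(C)=CCC1=C(O)[C@](/C=C\C(C)(C)O)(CC=C(C)C)C(=O)C(C(=O)C(C)C)=C1O | intermediate
19 | (4aR)-7-hydroxy-2,2-dimethyl-4a,8-bis(3-methylbut-2-en-1-yl)-6-(2-methylpropanoyl)-2H-chromen-5(4aH)-one | CC(C)=CCC1=C2OC(C)(C)C=C[C@@]2(CC=C(C)C)C(=O)C(C(=O)C(C)C)=C1O | target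

**Step count**

Total: 10 steps. Longest linear sequence: 9 steps (steps 1–5 and 7–10, from malonyl dichloride); step 6 is a one-step branch.

**Steps most likely to fail**

Step 4. The catalyst may discriminate poorly between the enantiotopic ester arms, or turn over slowly because both reacting vinyl groups sit on fully substituted carbons and the ester must rotate into its s-cis form before closing. The fallback sets out from 8 and returns at 10; it takes the stereocentre from a classical resolution instead of from the catalyst. The same lactone is closed without asymmetric induction using RuCl2(=CH-C6H4-2-OiPr)(1,3-dimesitylimidazolidin-2-ylidene), the second-generation Hoveyda–Grubbs catalyst, in toluene at 40–60 °C. This should give racemic 2-methylbut-3-en-2-yl 6,6-dimethyl-3-(3-methylbut-2-en-1-yl)-2-oxo-3,6-dihydro-2H-pyran-3-carboxylate F1. The conditions of step 5 then give racemic 6,6-dimethyl-3-(3-methylbut-2-en-1-yl)-2-oxo-3,6-dihydro-2H-pyran-3-carboxylic acid F2. This acid is resolved by crystallisation with 1-phenylethanamine (whichever enantiomer forms the less soluble salt with the (3S)-acid) as 1-phenylethanaminium (3S)-6,6-dimethyl-3-(3-methylbut-2-en-1-yl)-2-oxo-3,6-dihydro-2H-pyran-3-carboxylate F3. Acidification of the salt releases 10.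

Step 9. The second proton may be removed at the isobutyryl methine instead of C8, an enolate oxygen may attack the lactone, or the triacylmethane may lose an acyl group by retro-Claisen cleavage before ring A closes. The fallback sets out from 8 and returns at 18; it reverses the order of the two C–C bonds in the antipodal series. This is possible because the two carboxyl carbons on C4a are interchangeable until one is joined to C6 and the other to C8. Step 4 with the antipodal diolate complex should give 2-methylbut-3-en-2-yl (3R)-6,6-dimethyl-3-(3-methylbut-2-en-1-yl)-2-oxo-3,6-dihydro-2H-pyran-3-carboxylate F4. The conditions of steps 5 and 7 then give (3R)-6,6-dimethyl-3-(3-methylbut-2-en-1-yl)-2-oxo-3,6-dihydro-2H-pyran-3-carboxylic acid F5 and (3S)-6,6-dimethyl-3-(3-methylbut-2-en-1-yl)-2-oxo-3,6-dihydro-2H-pyran-3-carbonyl chloride F6. The dilithium dianion of 13 (LiN(iPr)2, two equivalents per diketone, THF, −78 °C, dianion in twofold excess) is acylated by the acid chloride at its terminal carbanion, the future C8. This should give (3R)-6,6-dimethyl-3-(3-methylbut-2-en-1-yl)-3-[6-methyl-2-(3-methylbut-2-en-1-yl)-3,5-dioxoheptanoyl]-3,6-dihydro-2H-pyran-2-one F7, in which the former acid chloride carbon is C8a. NaH in THF then closes ring A through the central diketone carbon C6 onto the lactone carbonyl, now C5. This is the Claisen mode by which linear tetracarbonyl chains give acylphloroglucinols; the carbinol is released and 18 should result in the required configuration.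

Step 10. The carbinol may close onto the C5 carbonyl instead of C8a, or the acid may add enol oxygens to the prenyl double bonds. The fallback sets out from 9 (together with 13) and returns at 19; it closes the pyran while C5 is still an ester, so that only C8a can accept the oxygen. The dilithium dianion of 13 is added to 9 in THF at −78 to 0 °C. Its terminal carbanion should attack the lactone carbonyl, the more electrophilic of the two hindered carboxyl groups, and open it to 2-methylbut-3-en-2-yl (2R)-2-[(1Z)-3-hydroxy-3-methylbut-1-en-1-yl]-8-methyl-2,4-bis(3-methylbut-2-en-1-yl)-3,5,7-trioxononanoate F8. PPTS in CH2Cl2 then dehydrates the carbinol onto C8a to give the alkylidene dihydropyran 2-methylbut-3-en-2-yl (3R)-2-(2,9-dimethyl-6,8-dioxodec-2-en-5-ylidene)-6,6-dimethyl-3-(3-methylbut-2-en-1-yl)-3,6-dihydro-2H-pyran-3-carboxylate F9, whose push–pull exocyclic alkene can equilibrate between its two geometries. KOC(CH3)3 in THF closes ring A by Dieckmann attack of C6 on the tertiary allyl ester with loss of 2-methylbut-3-en-2-olate, giving 19 after acidification.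

**Further compounds**

F1 | step 4 | racemic 2-methylbut-3-en-2-yl 6,6-dimethyl-3-(3-methylbut-2-en-1-yl)-2-oxo-3,6-dihydro-2H-pyran-3-carboxylate | O=C1OC(C)(C)C=CC1(CC=C(C)C)C(=O)OC(C)(C)C=C
F2 | step 4 | racemic 6,6-dimethyl-3-(3-methylbut-2-en-1-yl)-2-oxo-3,6-dihydro-2H-pyran-3-carboxylic acid | O=C1OC(C)(C)C=CC1(CC=C(C)C)C(=O)O
F3 | step 4 | 1-phenylethanaminium (3S)-6,6-dimethyl-3-(3-methylbut-2-en-1-yl)-2-oxo-3,6-dihydro-2H-pyran-3-carboxylate (the amine, a single enantiomer, is drawn without its configuration) | CC([NH3+])c1ccccc1.O=C1OC(C)(C)C=C[C@@]1(CC=C(C)C)C(=O)[O-]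
F4 | step 9 | 2-methylbut-3-en-2-yl (3R)-6,6-dimethyl-3-(3-methylbut-2-en-1-yl)-2-oxo-3,6-dihydro-2H-pyran-3-carboxylate | O=C1OC(C)(C)C=C[C@]1(CC=C(C)C)C(=O)OC(C)(C)C=C
F5 | step 9 | (3R)-6,6-dimethyl-3-(3-methylbut-2-en-1-yl)-2-oxo-3,6-dihydro-2H-pyran-3-carboxylic acid | O=C1OC(C)(C)C=C[C@]1(CC=C(C)C)C(=O)O
F6 | step 9 | (3S)-6,6-dimethyl-3-(3-methylbut-2-en-1-yl)-2-oxo-3,6-dihydro-2H-pyran-3-carbonyl chloride | O=C1OC(C)(C)C=C[C@]1(CC=C(C)C)C(Cl)=O
F7 | step 9 | (3R)-6,6-dimethyl-3-(3-methylbut-2-en-1-yl)-3-[6-methyl-2-(3-methylbut-2-en-1-yl)-3,5-dioxoheptanoyl]-3,6-dihydro-2H-pyran-2-one | O=C1OC(C)(C)C=C[C@]1(CC=C(C)C)C(=O)C(CC=C(C)C)C(=O)CC(=O)C(C)C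
F8 | step 10 | 2-methylbut-3-en-2-yl (2R)-2-[(1Z)-3-hydroxy-3-methylbut-1-en-1-yl]-8-methyl-2,4-bis(3-methylbut-2-en-1-yl)-3,5,7-trioxononanoate | C=CC(C)(C)OC(=O)[C@](CC=C(C)C)(/C=C\C(C)(C)O)C(=O)C(CC=C(C)C)C(=O)CC(=O)C(C)C
F9 | step 10 | 2-methylbut-3-en-2-yl (3R)-2-(2,9-dimethyl-6,8-dioxodec-2-en-5-ylidene)-6,6-dimethyl-3-(3-methylbut-2-en-1-yl)-3,6-dihydro-2H-pyran-3-carboxylate | C=CC(C)(C)OC(=O)[C@]1(CC=C(C)C)C=CC(C)(C)OC1=C(CC=C(C)C)C(=O)CC(=O)C(C)C
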